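1. The target stands at 0.2 % in Wednesday's run and 2.0 % in Sunday's at their last readings, while the electrophile has lost 11.4 % and 11.6 %.

the same everywhere: electrophile 39 mM; protonated nucleophile 1.05 equiv
- Wednesday's: free base 0.50 equiv; run made earlier
- Sunday's: free base 2 equiv; run made earlier
- flask: free base 1.00 equiv; time 30 min

| run | time / min | electrophile / % | target / % |
|---|---|---|---|
| Wednesday's | 4.00 | 98.5 | 0.4 |
| Wednesday's | 8.00 | 97.0 | 0 |
| Wednesday's | 10.0 | 93.3 | 0.4 |
| Wednesday's | 15.0 | 92.4 | 0 |
| Wednesday's | 20.0 | 88.6 | 0.2 |
| Sunday's | 1.33 | 99.8 | 0.4 |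
| Sunday's | 2.50 | 97.6 | 1.3 |
| Sunday's | 5.00 | 96.3 | 0.2 |
| Sunday's | 10.0 | 93.7 | 0.5 |
| Sunday's | 20.0 | 88.4 | 2.0 |

(standard deviation of a reading: 1 percentage point)

- the analysis behind the earlier runs scatters by 1 percentage point, standard deviation
- the earlier runs do not show how much of nucleophile is bound; that part of a forecast is a guess

1. part of the electrophile that has reacted at 30 min
2. share of the unused nucleophile that is free and not bound as protonated nucleophile, at 30 min

2. Here is the oddity. Sunday's run holds 4.00 times the free base of Wednesday's run, yet after 20.0 min the electrophile stands at 88.6 % and 88.4 %, which are 0.2 percentage points apart, inside the scatter of 1 point.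

3. So I freeze what does not move. The last readings give 0.00605 min⁻¹ for Wednesday's run and 0.00616 min⁻¹ for Sunday's run, and I carry their mean, 0.00611 min⁻¹. This is the loss constant, a pseudo-first-order constant read off these two runs at 39 mM of electrophile: the logarithm of charged over remaining electrophile, divided by the time.

4. The charge of 1.00 equiv in this flask lies between those two runs, so I reckon 16.7 % reacted at 30 min. The runs do not show how much nucleophile is bound, so my constant gives no free share.

5. The forecast says 16.5 % reacted and 70 % free, and it notes: "The runs say nothing about the proton-transfer equilibrium".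

6. This flask gives 15.1 % reacted and a free share of 1.16 %.

    electrophile + nucleophile → acid set free + target (k = 0.0667 M⁻¹ s⁻¹)
    nucleophile + acid set free ⇌ protonated nucleophile, settled at all times (K = 91000 M⁻¹)
    acid set free + free base ⇌ salt of the base (K = 4.80 × 10⁵ M⁻¹, k = 0.602 M⁻¹ s⁻¹)
    electrophile + acid set free → side product A (k = 0.0320 M⁻¹ s⁻¹)
    electrophile + target → side product B (k = 0.0743 M⁻¹ s⁻¹)
    free base ⇌ dormant form (K = 19.0, k = 0.0187 s⁻¹)

7. The flask and the forecast part on the free share, 1.16 % against 70 %. By the same logarithm, the loss constant of this flask is 0.00546 min⁻¹, beside the 0.00611 min⁻¹ I read off the two runs with their scatter. The neighbouring flask keeps the equivalents and the time but holds 16 mM of electrophile instead of 39 mM. The frozen constant gives it 16.7 % reacted, but it reacts 9.36 %, with a free share of 1.86 %. Its loss constant is 0.00328 min⁻¹, lower than the 0.00546 min⁻¹ of this flask.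

All runs were computed for substances that don't exist, and the scatter is random.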